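## Analysis of the target

Target 29 is an achiral macrocyclic bis(bibenzyl). Four benzene rings are joined into an 18-membered ring by two diaryl ether oxygens and two CH2–CH2 bridges. Ring positions are written with a hyphen: ring A has OMe at A-1, OH at A-4, the bridge CH2 at A-5 and the ether oxygen at A-6; ring B is meta-linked (O at B-1, CH2 at B-3); ring C has CH2 at C-1, the ether oxygen at C-3 and OH at C-4; ring D is para-linked (O at D-1, CH2 at D-4). There is no stereocentre, and the ring is large and flexible enough that no stable atropisomer is expected. The sensitive groups are the two free phenols. Ring A is an electron-rich hydroquinone monomethyl ether that oxidises easily, so both phenols travel protected and are released last under reductive conditions. The first difficulty is ring A itself: four contiguous substituents, two para oxygens that must end up different (one methylated, one free), and an ether oxygen at A-6 flanked on both sides, which makes a late diaryl ether coupling there unattractive. The second difficulty is closing the 18-membered ring. The strategy rests on the fact that the A-1 OMe / A-4 OH pair with neighbouring A-6 aryloxy and A-5 alkyl groups is exactly the pattern that a 2-alkyl-3-aryloxy-4-methoxy-4-vinylcyclobutenone (14) delivers on thermal ring expansion. The carbonyl carbon becomes A-4, C-2 becomes A-5, C-3 becomes A-6, the quaternary carbon becomes A-1, and the vinyl carbons become A-2 and A-3.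

## Retrosynthetic reasoning

**29 from 28.** The two phenols at A-4 and C-4 are masked as benzyl ethers in 28. Hydrogenolysis is the last step because by then no aryl halide or alkene remains that could be reduced.

**28 from 26 (through 27).** The macrocycle is opened at the B-3–CH2 bond. This sp2–sp3 bond is chosen because ring B can then enter as the cheap bromophenol 9, whose bromine is inert to all squarate chemistry and to the thermal step and later serves as the coupling handle. The closure site is also remote from the crowded ring A. Forward, the vinyl group on ring C of 26 is hydroborated to borane 27, which must couple intramolecularly with the ring B bromide.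

**26 from 19 and 25.** The C-3–O bond of the D–O–C ether is cut, giving phenol 19 and boronic acid 25. An oxidative copper coupling at room temperature tolerates the aryl bromide and the styrene. The ring C unit is attached only now because its 4-alkoxystyrene would not survive the acidic steps of the squarate sequence.

**19 from 17 (through 18).** This is a protecting-group exchange: the A-4 hydroxyl of 17 is benzylated (18) and the D-1 silyl ether is then removed. The silyl group is needed up to this point because it withstands Grignard formation, aqueous acid and heat.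

**17 from 14 (key disconnection).** Ring A is opened at the A-3–A-4 bond to dienylketene 15, and 15 is closed back to the four-membered ring of 14. This replaces the regiochemical problems of a tetrasubstituted arene with the ordered substitution of a squarate. Forward, 14 must open with the vinyl group turned toward the ketene and then close through dienone 16 to the phenol.

**14 from 11 and 12.** The bond between the quaternary carbon and the vinyl group is cut, and the methyl is removed from oxygen. Forward, vinyl Grignard 12 must add to the carbonyl of 11 that lies next to the aryloxy-bearing carbon, giving carbinol 13, which is then O-methylated.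

**11 from 8 and 9 (through 10).** The hindered A-6–O–B-1 ether is cut here, where the future A-6 is an sp2 carbon of a vinylogous acid chloride (10). It can then be made by simple addition–elimination with phenol 9 instead of by arylation of a doubly flanked phenol.

**8 from 7, and 7 from 2 and 3 (2 from 1).** The vinylogous acid 8 comes from isopropyl ester 7 by hydrolysis. Ester 7 is cut at the bond between the ring carbon and the CH2 of the D–A bridge, leading to squarate 3 and Grignard 4, made from bromide 2, the silyl ether of phenol 1.

**25 from 20 (through 21 and 22).** The boronic acid comes from bromide 22 by halogen–metal exchange. The vinyl group of 22 comes from aldehyde 21 by methylenation, and 21 from phenol 20 by benzylation.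

## Alternatives that were turned down

**Alternative 1:** The D–A bridge is cut between its two methylene carbons with a sulfur atom inserted. The forward key step is photolysis or flash vacuum pyrolysis of the 19-membered dibenzylic sulfone A2, which expels its sulfonyl unit as a gas; the two tethered benzylic radicals recombine to the diisopropyl ether of the target macrocycle A1.
- For: thioether macrocyclisation from a bis(benzylic halide) is one of the most dependable cyclophane closures, and the contraction is intramolecular and needs no dilution. On ring closure this plan is stronger than the chosen one.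
- Against: the benzylic radical on ring A sits between two ortho substituents. Pyrolysis temperatures threaten the isopropyl ethers by elimination, and photolysis of diaryl ethers invites rearrangement. Two isopropyl ethers must finally be removed beside a methyl ether.
- Decisive point: ring A still has to be bought or built as a tetrasubstituted arene, with the flanked A-6 ether made by a hindered coupling. The chosen strategy instead assembles ring A with all four groups placed and the oxygens differentiated in one step.

**Alternative 2:** The B–C bridge is cut at both of its aryl–carbon bonds into three components. A ring C aryllithium adds to a vinylboronic ester, and a palladium catalyst with a ferrocenyl bisphosphine couples the resulting ate complex with a ring B aryl triflate by 1,2-aryl migration, giving the open-chain boronate A3.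
- For: one step forges both bonds of the bridge and unites two halves convergently. On convergence of fragment union it is equal or better.
- Against: A3 carries a benzylic boronate and a stereocentre that the target does not need, so an extra protodeboronation follows and the enantiocontrol of the method is wasted. Ring closure is then left to the D–A bridge between two benzylic carbons, one of them on the crowded ring A. Ring A is again a prefabricated arene.
- Comparison: the chosen route makes the same B–C bridge by hydroboration and alkyl–aryl coupling, which closes the macrocycle at the same time and leaves no superfluous group.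

**Alternative 3:** The A-6–O bond is cut as the ring-closing bond. A fluoride source frees the ring B phenoxide, which adds to the bromine-bearing β-carbon of a ring A quinone monoketal and expels bromide, giving the macrocyclic 3-aryloxy quinone monoketal A4; reduction then aromatises it.
- For: closure is metal-free and mild, and the ketal carbon becomes A-1 OMe while the carbonyl becomes A-4 OH. On oxygen differentiation it equals the chosen plan, and on mildness of the ring closure it is stronger.
- Against: the attacked carbon lies between the quaternary ketal carbon and the substituted A-5 and is the most hindered site of the dienone, while the unsubstituted enone carbon is an open competing acceptor. The ketal is labile, and the precursor needs a brominated tetrasubstituted phenol made with regiochemical risk.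
- Comparison: the chosen strategy fixes the aryloxy group at the squarate stage, where only one leaving group exists, so nothing depends on the site selectivity of a macrocyclisation.

Key step: step 7

Remark on the chemistry: 5, 6, 13 and 14 each contain one stereocentre and are made and used as racemates; that centre is erased on aromatisation, and the target is achiral.

## Route

Step 1
Reactants: 1 4-(2-bromoethyl)phenol
Product: 2 [4-(2-bromoethyl)phenoxy]triisopropylsilane
Conditions: TIPSCl, imidazole, DMF, 0 °C to rt
Reagents that add atoms: chlorotriisopropylsilane, CC(C)[Si](Cl)(C(C)C)C(C)C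
Why: Silylation of a phenol with a silyl chloride and imidazole; the weak base does not provoke alkylation by the primary bromide, and the bulky aryl silyl ether is chosen to survive Grignard formation and the aqueous acid of step 3.

Step 2
Reactants: 2 [4-(2-bromoethyl)phenoxy]triisopropylsilane; 3 diisopropyl squarate
Product: 7 3-isopropoxy-4-{2-[4-(triisopropylsilyloxy)phenyl]ethyl}cyclobut-3-ene-1,2-dione, via Grignard reagent 4 (not isolated), via bromomagnesium alkoxide adduct 5 (not isolated), via trifluoroacetate 6 (not isolated)
Conditions: Mg, THF, rt to 40 °C; add to 3, THF, −78 °C; (CF3CO)2O, −78 to −20 °C; H2O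
Reagents that add atoms: water, O
Why: Grignard formation from a primary bromide and 1,2-addition to one carbonyl of the squarate ester, followed by the known trifluoroacetylation and hydrolysis of the adduct, in which ionisation assisted by the isopropoxy group, attack of water and loss of isopropanol give the 3-alkyl-4-alkoxycyclobutenedione. Mono-addition is expected because adduct 5 is no longer a 1,2-dione.

Step 3
Reactants: 7 3-isopropoxy-4-{2-[4-(triisopropylsilyloxy)phenyl]ethyl}cyclobut-3-ene-1,2-dione
Product: 8 3-hydroxy-4-{2-[4-(triisopropylsilyloxy)phenyl]ethyl}cyclobut-3-ene-1,2-dione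
Conditions: 2 M aq. HCl, THF, rt to 40 °C
Reagents that add atoms: water, O
Why: Acid hydrolysis of a vinylogous ester by addition–elimination of water at the isopropoxy-bearing carbon, giving the strongly acidic semisquaric acid. A hindered aryl silyl ether is cleaved by fluoride or base far more readily than by dilute acid and should persist.

Step 4
Reactants: 8 3-hydroxy-4-{2-[4-(triisopropylsilyloxy)phenyl]ethyl}cyclobut-3-ene-1,2-dione; 9 3-bromophenol
Product: 11 3-(3-bromophenoxy)-4-{2-[4-(triisopropylsilyloxy)phenyl]ethyl}cyclobut-3-ene-1,2-dione, via chlorocyclobutenedione 10 (not isolated)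
Conditions: (COCl)2, DMF (cat.), CH2Cl2, 0 °C to rt, evaporate; 9, pyridine, CH2Cl2, −20 to 0 °C
Reagents that add atoms: none
Why: The vinylogous acid is turned into its vinylogous acid chloride, which the phenol displaces by addition–elimination as in an acyl substitution. The crowded A-6–O–B-1 ether is thus formed at an activated sp2 carbon and not at a doubly flanked arene position.

Step 5
Reactants: 11 3-(3-bromophenoxy)-4-{2-[4-(triisopropylsilyloxy)phenyl]ethyl}cyclobut-3-ene-1,2-dione; 12 vinylmagnesium bromide
Product: 13 rac-3-(3-bromophenoxy)-4-hydroxy-2-{2-[4-(triisopropylsilyloxy)phenyl]ethyl}-4-vinylcyclobut-2-en-1-one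
Conditions: THF, −78 °C; sat. aq. NH4Cl, −78 °C
Reagents that add atoms: none
Why: Grignard 1,2-addition to the more electrophilic carbonyl of a 3-oxy-substituted cyclobutenedione; the carbonyl beside the alkyl-bearing carbon is a vinylogous ester through the aryloxy oxygen and is deactivated, so attack should occur at the carbonyl beside the aryloxy carbon. The new quaternary stereocentre forms as a racemate, which is immaterial.

Step 6
Reactants: 13 rac-3-(3-bromophenoxy)-4-hydroxy-2-{2-[4-(triisopropylsilyloxy)phenyl]ethyl}-4-vinylcyclobut-2-en-1-one
Product: 14 rac-3-(3-bromophenoxy)-4-methoxy-2-{2-[4-(triisopropylsilyloxy)phenyl]ethyl}-4-vinylcyclobut-2-en-1-one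
Conditions: MeI, Ag2O, MeCN, rt, dark
Reagents that add atoms: iodomethane, CI
Why: O-Methylation of a tertiary carbinol with silver oxide and methyl iodide (Purdie methylation); the nearly neutral conditions avoid the alkoxide, which could open the hydroxycyclobutenone or expel the aryloxide.

Step 7
Reactants: 14 rac-3-(3-bromophenoxy)-4-methoxy-2-{2-[4-(triisopropylsilyloxy)phenyl]ethyl}-4-vinylcyclobut-2-en-1-one
Product: 17 3-(3-bromophenoxy)-4-methoxy-2-{2-[4-(triisopropylsilyloxy)phenyl]ethyl}phenol, via dienylketene 15 (not isolated), via cyclohexa-2,4-dienone 16 (not isolated)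
Conditions: degassed toluene (0.02 M), 110 °C, Ar (p-xylene, 138 °C if slow)
Reagents that add atoms: none
Why: On heating, the cyclobutenone should undergo conrotatory 4π electrocyclic opening of the bond between the carbonyl carbon and the quaternary carbon to give dienylketene 15, with the methoxy group, the stronger donor on that carbon, rotating outward and the vinyl group inward, next to the ketene. Ketene 15 then closes by thermal disrotatory 6π electrocyclisation between the ketene carbon and the vinyl terminus, forming the A-3–A-4 bond and ring A as dienone 16, and enolisation gives phenol 17. The closest known reaction type is the Moore rearrangement of squarate-derived 4-alkenyl-4-alkoxycyclobutenones into 4-alkoxyphenols. The ketene oxygen ends as the free A-4 hydroxyl and the quaternary methoxy as A-1 OMe, so the two hydroquinone oxygens emerge differentiated, while the arylethyl and aryloxy groups are carried unchanged to A-5 and A-6. No stereocentre is formed, and the racemic centre of 14 is erased. The step needs torquoselectivity, secured by the outward preference of the alkoxy donor, and regioselective ring opening, secured because only one ring bond joins the sp3 carbon to the carbonyl. Dilution and exclusion of air and nucleophiles protect the ketene and the electron-rich phenol.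

Step 8
Reactants: 17 3-(3-bromophenoxy)-4-methoxy-2-{2-[4-(triisopropylsilyloxy)phenyl]ethyl}phenol
Product: 18 (4-{2-[6-(benzyloxy)-2-(3-bromophenoxy)-3-methoxyphenyl]ethyl}phenoxy)triisopropylsilane
Conditions: BnBr, K2CO3, acetone, 50 °C
Reagents that add atoms: benzyl bromide, BrCc1ccccc1
Why: Williamson etherification of the only free phenol; anhydrous carbonate in acetone should leave the hindered aryl silyl ether intact. Benzyl is chosen so that the A-4 and C-4 oxygens are released together at the end.

Step 9
Reactants: 18 (4-{2-[6-(benzyloxy)-2-(3-bromophenoxy)-3-methoxyphenyl]ethyl}phenoxy)triisopropylsilane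
Product: 19 4-{2-[6-(benzyloxy)-2-(3-bromophenoxy)-3-methoxyphenyl]ethyl}phenol
Conditions: TBAF, THF, 0 °C
Reagents that add atoms: none
Why: Fluoride cleavage of an aryl silyl ether; benzyl, methyl and diaryl ethers and the aryl bromide are inert to fluoride.

Step 10
Reactants: 20 3-bromo-4-hydroxybenzaldehyde
Product: 21 4-(benzyloxy)-3-bromobenzaldehyde
Conditions: BnBr, K2CO3, DMF, rt
Reagents that add atoms: benzyl bromide, BrCc1ccccc1
Why: Williamson benzylation of an acidic phenol; the aldehyde is untouched.

Step 11
Reactants: 21 4-(benzyloxy)-3-bromobenzaldehyde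
Product: 22 1-(benzyloxy)-2-bromo-4-vinylbenzene
Conditions: Ph3PCH3Br, KOtBu, THF, 0 °C to rt
Reagents that add atoms: methyltriphenylphosphonium bromide, C[P+](c1ccccc1)(c1ccccc1)c1ccccc1.[Br-]
Why: Wittig methylenation of an aromatic aldehyde with the non-stabilised ylide.

Step 12
Reactants: 22 1-(benzyloxy)-2-bromo-4-vinylbenzene
Product: 25 [2-(benzyloxy)-5-vinylphenyl]boronic acid, via aryllithium 23 (not isolated), via lithium aryltriisopropoxyborate 24 (not isolated)
Conditions: n-BuLi, THF, −78 °C; B(OiPr)3, −78 °C to rt; 1 M aq. HCl, 0 °C, brief
Reagents that add atoms: triisopropyl borate, CC(C)OB(OC(C)C)OC(C)C; water, O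
Why: Bromine–lithium exchange at −78 °C is much faster than addition of butyllithium to the styrene; the aryllithium is trapped by the borate and the ate complex is hydrolysed. The acid contact is kept cold and short to spare the acid-sensitive 4-alkoxystyrene.

Step 13
Reactants: 19 4-{2-[6-(benzyloxy)-2-(3-bromophenoxy)-3-methoxyphenyl]ethyl}phenol; 25 [2-(benzyloxy)-5-vinylphenyl]boronic acid
Product: 26 1-(benzyloxy)-2-[2-(4-{[2-(benzyloxy)-5-vinylphenyl]oxy}phenyl)ethyl]-3-(3-bromophenoxy)-4-methoxybenzene
Conditions: Cu(OAc)2, pyridine, 4 Å MS, CH2Cl2, dry air, rt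
Reagents that add atoms: none
Why: Chan–Lam coupling of a phenol with an arylboronic acid, with the copper turned over by oxygen; at room temperature it does not touch the aryl bromide or the styrene, which is why this C–O bond is made by copper and boron and not by palladium.

Step 14
Reactants: 26 1-(benzyloxy)-2-[2-(4-{[2-(benzyloxy)-5-vinylphenyl]oxy}phenyl)ethyl]-3-(3-bromophenoxy)-4-methoxybenzene
Product: 28 dibenzyl ether of the target macrocycle (benzyl on the A-4 and C-4 oxygens), via B-alkyl-9-BBN borane 27 (not isolated)
Conditions: 9-BBN, THF, rt; slow addition to PdCl2(dppf), AsPh3, Cs2CO3, DMF/THF/H2O, 60 °C, ca. 1 mM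
Reagents that add atoms: none
Why: 9-BBN hydroborates the styrene at its terminal carbon; the alkylborane, activated by base, transmetallates to the arylpalladium bromide formed at ring B, and reductive elimination forms the B-3–CH2 bond and closes the 18-membered ring (B-alkyl Suzuki–Miyaura macrocyclisation). Slow addition keeps the open-chain borane dilute so that ring closure outruns oligomerisation.

Step 15
Reactants: 28 dibenzyl ether of the target macrocycle
Product: 29 target macrocycle CNP0179896.0
Conditions: H2 (1 atm), 10% Pd/C, EtOAc/EtOH, rt
Reagents that add atoms: none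
Why: Hydrogenolysis of two aryl benzyl ethers; methyl and diaryl ethers are stable, and no other reducible group remains.

## Compound list

1 | 4-(2-bromoethyl)phenol | Oc1ccc(CCBr)cc1 | starting material
2 | [4-(2-bromoethyl)phenoxy]triisopropylsilane | CC(C)[Si](Oc1ccc(CCBr)cc1)(C(C)C)C(C)C | intermediate
3 | diisopropyl squarate | CC(C)OC1=C(OC(C)C)C(=O)C1=O | starting material
4 | {2-[4-(triisopropylsilyloxy)phenyl]ethyl}magnesium bromide | Br[Mg]CCc1ccc(O[Si](C(C)C)(C(C)C)C(C)C)cc1 | intermediate
5 | bromomagnesium alkoxide of rac-4-hydroxy-2,3-diisopropoxy-4-{2-[4-(triisopropylsilyloxy)phenyl]ethyl}cyclobut-2-en-1-one | CC(C)OC1=C(OC(C)C)C(O[Mg]Br)(CCc2ccc(O[Si](C(C)C)(C(C)C)C(C)C)cc2)C1=O | intermediate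
6 | trifluoroacetate of the same carbinol (racemic) | CC(C)OC1=C(OC(C)C)C(OC(=O)C(F)(F)F)(CCc2ccc(O[Si](C(C)C)(C(C)C)C(C)C)cc2)C1=O | intermediate
7 | 3-isopropoxy-4-{2-[4-(triisopropylsilyloxy)phenyl]ethyl}cyclobut-3-ene-1,2-dione | CC(C)OC1=C(CCc2ccc(O[Si](C(C)C)(C(C)C)C(C)C)cc2)C(=O)C1=O | intermediate
8 | 3-hydroxy-4-{2-[4-(triisopropylsilyloxy)phenyl]ethyl}cyclobut-3-ene-1,2-dione | OC1=C(CCc2ccc(O[Si](C(C)C)(C(C)C)C(C)C)cc2)C(=O)C1=O | intermediate
9 | 3-bromophenol | Oc1cccc(Br)c1 | starting material
10 | 3-chloro-4-{2-[4-(triisopropylsilyloxy)phenyl]ethyl}cyclobut-3-ene-1,2-dione | ClC1=C(CCc2ccc(O[Si](C(C)C)(C(C)C)C(C)C)cc2)C(=O)C1=O | intermediate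
11 | 3-(3-bromophenoxy)-4-{2-[4-(triisopropylsilyloxy)phenyl]ethyl}cyclobut-3-ene-1,2-dione | O=C1C(=O)C(Oc2cccc(Br)c2)=C1CCc1ccc(O[Si](C(C)C)(C(C)C)C(C)C)cc1 | intermediate
12 | vinylmagnesium bromide | C=C[Mg]Br | starting material
13 | rac-3-(3-bromophenoxy)-4-hydroxy-2-{2-[4-(triisopropylsilyloxy)phenyl]ethyl}-4-vinylcyclobut-2-en-1-one | C=CC1(O)C(Oc2cccc(Br)c2)=C(CCc2ccc(O[Si](C(C)C)(C(C)C)C(C)C)cc2)C1=O | intermediate
14 | rac-3-(3-bromophenoxy)-4-methoxy-2-{2-[4-(triisopropylsilyloxy)phenyl]ethyl}-4-vinylcyclobut-2-en-1-one | C=CC1(OC)C(Oc2cccc(Br)c2)=C(CCc2ccc(O[Si](C(C)C)(C(C)C)C(C)C)cc2)C1=O | intermediate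
15 | (3Z)-3-(3-bromophenoxy)-4-methoxy-2-{2-[4-(triisopropylsilyloxy)phenyl]ethyl}hexa-1,3,5-trien-1-one | O=C=C(CCc1ccc(O[Si](C(C)C)(C(C)C)C(C)C)cc1)/C(Oc1cccc(Br)c1)=C(\C=C)OC | intermediate
16 | 3-(3-bromophenoxy)-4-methoxy-2-{2-[4-(triisopropylsilyloxy)phenyl]ethyl}cyclohexa-2,4-dien-1-one | O=C1CC=C(OC)C(Oc2cccc(Br)c2)=C1CCc1ccc(O[Si](C(C)C)(C(C)C)C(C)C)cc1 | intermediate
17 | 3-(3-bromophenoxy)-4-methoxy-2-{2-[4-(triisopropylsilyloxy)phenyl]ethyl}phenol | COc1ccc(O)c(CCc2ccc(O[Si](C(C)C)(C(C)C)C(C)C)cc2)c1Oc1cccc(Br)c1 | intermediate
18 | (4-{2-[6-(benzyloxy)-2-(3-bromophenoxy)-3-methoxyphenyl]ethyl}phenoxy)triisopropylsilane | COc1ccc(OCc2ccccc2)c(CCc2ccc(O[Si](C(C)C)(C(C)C)C(C)C)cc2)c1Oc1cccc(Br)c1 | intermediate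
19 | 4-{2-[6-(benzyloxy)-2-(3-bromophenoxy)-3-methoxyphenyl]ethyl}phenol | COc1ccc(OCc2ccccc2)c(CCc2ccc(O)cc2)c1Oc1cccc(Br)c1 | intermediate
20 | 3-bromo-4-hydroxybenzaldehyde | O=Cc1ccc(O)c(Br)c1 | starting material
21 | 4-(benzyloxy)-3-bromobenzaldehyde | O=Cc1ccc(OCc2ccccc2)c(Br)c1 | intermediate
22 | 1-(benzyloxy)-2-bromo-4-vinylbenzene | C=Cc1ccc(OCc2ccccc2)c(Br)c1 | intermediate
23 | [2-(benzyloxy)-5-vinylphenyl]lithium | [Li]c1cc(C=C)ccc1OCc1ccccc1 | intermediate
24 | lithium [2-(benzyloxy)-5-vinylphenyl]triisopropoxyborate | [Li+].CC(C)O[B-](OC(C)C)(OC(C)C)c1cc(C=C)ccc1OCc1ccccc1 | intermediate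
25 | [2-(benzyloxy)-5-vinylphenyl]boronic acid | OB(O)c1cc(C=C)ccc1OCc1ccccc1 | intermediate
26 | 1-(benzyloxy)-2-[2-(4-{[2-(benzyloxy)-5-vinylphenyl]oxy}phenyl)ethyl]-3-(3-bromophenoxy)-4-methoxybenzene | COc1ccc(OCc2ccccc2)c(CCc2ccc(Oc3cc(C=C)ccc3OCc3ccccc3)cc2)c1Oc1cccc(Br)c1 | intermediate
27 | B-alkyl-9-BBN borane from 26 (9-borabicyclo[3.3.1]nonan-9-yl on the terminal carbon of the former vinyl group) | COc1ccc(OCc2ccccc2)c(CCc2ccc(Oc3cc(CCB4C5CCCC4CCC5)ccc3OCc3ccccc3)cc2)c1Oc1cccc(Br)c1 | intermediate
28 | dibenzyl ether of the target macrocycle (benzyl on the A-4 and C-4 oxygens) | COc1ccc(OCc3ccccc3)c2c1Oc1cccc(c1)CCc1ccc(OCc3ccccc3)c(c1)Oc1ccc(cc1)CC2 | intermediate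
29 | target macrocycle CNP0179896.0 | COc1ccc(O)c2c1Oc1cccc(c1)CCc1ccc(O)c(c1)Oc1ccc(cc1)CC2 | target

## Step count and risk

Total step count: 15. Longest linear sequence: 12 (steps 1–9 and 13–15); steps 10–12 form the side branch to boronic acid 25.

**Step 7 (key step).** The most likely failure is diversion of dienylketene 15 before it closes. Part of the ring opening may occur with the methoxy group turned inward, which leaves the vinyl group out of reach, or the ketene may be captured by traces of nucleophiles or dimerise. The fallback sets out from carbinol 13 and returns at 17. The free carbinol, whose hydroxyl is the stronger outward-rotating donor, is heated in degassed toluene in the classical hydroxy version of the ring expansion to give 2-(3-bromophenoxy)-3-{2-[4-(triisopropylsilyloxy)phenyl]ethyl}benzene-1,4-diol F1. F1 is then monomethylated with one equivalent of MeI and K2CO3 in acetone. The hydroxyl beside the aryloxy group is the more acidic and the less shielded, so it should react first, but 17 would have to be separated from its regioisomer. This gives up the built-in oxygen differentiation in exchange for the better-precedented ring opening.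

**Step 14.** Intermolecular coupling to dimers and oligomers may outrun the 18-membered closure, and the alkylpalladium intermediate may be lost by protodeboronation or β-hydride elimination. The fallback sets out from 26 and returns at 29, changing both the bond-forming mode and the oxidation level of the bridge. The ring B bromide is vinylated (potassium vinyltrifluoroborate, PdCl2(dppf), Cs2CO3, THF/H2O) to the divinyl compound 1-(benzyloxy)-2-[2-(4-{[2-(benzyloxy)-5-vinylphenyl]oxy}phenyl)ethyl]-4-methoxy-3-(3-vinylphenoxy)benzene F2. Ring-closing metathesis with second-generation Grubbs catalyst at high dilution gives the macrocyclic stilbene F3 (drawn as Z; the geometry is immaterial). The conditions of step 15 then saturate the alkene and remove both benzyl groups to give 29.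

**Step 5.** Three processes compete with the wanted 1,2-addition: conjugate addition–elimination that expels the aryloxide, attack at the other carbonyl (the aryloxy group deactivates it less than an alkoxy group would), and deprotonation of the side-chain CH2 by the basic Grignard reagent. The fallback sets out from 11 and returns at 14, bringing in the two carbons at the alkyne level with a less basic, strictly 1,2-selective nucleophile. Ethynylmagnesium bromide in THF at −78 °C gives rac-3-(3-bromophenoxy)-4-ethynyl-4-hydroxy-2-{2-[4-(triisopropylsilyloxy)phenyl]ethyl}cyclobut-2-en-1-one F4. Methylation with MeOTf and 2,6-di-tert-butyl-4-methylpyridine (silver is avoided because of the terminal alkyne) gives the 4-ethynyl-4-methoxy analogue F5. Semihydrogenation over Pd/CaCO3 poisoned with Pb(OAc)2 and quinoline then gives 14.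

**Step 4.** The chlorocyclobutenedione 10 is a highly electrophilic vinylogous acid chloride with an enolisable side chain and may decompose before the phenol intercepts it; hydrogen chloride may also attack the silyl ether, a risk shared with the aqueous acid of step 3. The fallback sets out from Grignard reagent 4 and returns at 11, skipping steps 3 and 4. Squaric acid dichloride F6 and two equivalents of 9 with pyridine give bis(3-bromophenyl) squarate F7. Addition of 4 at −78 °C gives the carbinol adduct rac-2,3-bis(3-bromophenoxy)-4-hydroxy-4-{2-[4-(triisopropylsilyloxy)phenyl]ethyl}cyclobut-2-en-1-one F8, which on the acid treatment used for squarate adducts loses 9 and gives 11. A direct addition–elimination of the Grignard reagent on F7 would lead to the same product.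

**Step 13.** The ortho-alkoxy boronic acid may protodeboronate or homocouple faster than it transfers its aryl group to the phenol. The fallback sets out from 19 and 22 and returns at 26, replacing the boron partner by an aryl iodide and the oxidative coupling by an Ullmann ether synthesis. Bromide 22 is converted by n-BuLi at −78 °C and then I2 into 1-(benzyloxy)-2-iodo-4-vinylbenzene F9. F9 is coupled with 19 using CuI, N,N-dimethylglycine and Cs2CO3 in dioxane at 90 °C, relying on the faster reaction of the iodide over the ring B bromide and on an excess of F9.

## Further compounds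

F1 | step 7 | 2-(3-bromophenoxy)-3-{2-[4-(triisopropylsilyloxy)phenyl]ethyl}benzene-1,4-diol | Oc1ccc(O)c(CCc2ccc(O[Si](C(C)C)(C(C)C)C(C)C)cc2)c1Oc1cccc(Br)c1
F2 | step 14 | 1-(benzyloxy)-2-[2-(4-{[2-(benzyloxy)-5-vinylphenyl]oxy}phenyl)ethyl]-4-methoxy-3-(3-vinylphenoxy)benzene | COc1ccc(OCc2ccccc2)c(CCc2ccc(Oc3cc(C=C)ccc3OCc3ccccc3)cc2)c1Oc1cccc(C=C)c1
F3 | step 14 | macrocyclic (Z)-stilbene, dibenzyl ether, with a CH=CH bridge between ring B and ring C | COc1ccc(OCc3ccccc3)c2c1Oc1cccc(c1)/C=C\c1ccc(OCc3ccccc3)c(c1)Oc1ccc(cc1)CC2
F4 | step 5 | rac-3-(3-bromophenoxy)-4-ethynyl-4-hydroxy-2-{2-[4-(triisopropylsilyloxy)phenyl]ethyl}cyclobut-2-en-1-one | C#CC1(O)C(Oc2cccc(Br)c2)=C(CCc2ccc(O[Si](C(C)C)(C(C)C)C(C)C)cc2)C1=O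
F5 | step 5 | rac-3-(3-bromophenoxy)-4-ethynyl-4-methoxy-2-{2-[4-(triisopropylsilyloxy)phenyl]ethyl}cyclobut-2-en-1-one | C#CC1(OC)C(Oc2cccc(Br)c2)=C(CCc2ccc(O[Si](C(C)C)(C(C)C)C(C)C)cc2)C1=O
F6 | step 4 | squaric acid dichloride (3,4-dichlorocyclobut-3-ene-1,2-dione) | ClC1=C(Cl)C(=O)C1=O
F7 | step 4 | bis(3-bromophenyl) squarate (3,4-bis(3-bromophenoxy)cyclobut-3-ene-1,2-dione) | O=C1C(=O)C(Oc2cccc(Br)c2)=C1Oc1cccc(Br)c1
F8 | step 4 | rac-2,3-bis(3-bromophenoxy)-4-hydroxy-4-{2-[4-(triisopropylsilyloxy)phenyl]ethyl}cyclobut-2-en-1-one | O=C1C(Oc2cccc(Br)c2)=C(Oc2cccc(Br)c2)C1(O)CCc1ccc(O[Si](C(C)C)(C(C)C)C(C)C)cc1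
F9 | step 13 | 1-(benzyloxy)-2-iodo-4-vinylbenzene | C=Cc1ccc(OCc2ccccc2)c(I)c1
A1 | alternative 1 | diisopropyl ether of the target macrocycle | COc1ccc(OC(C)C)c2c1Oc1cccc(c1)CCc1ccc(OC(C)C)c(c1)Oc1ccc(cc1)CC2
A2 | alternative 1 | 19-membered dibenzylic sulfone with CH2–SO2–CH2 in place of the D–A bridge | COc1ccc(OC(C)C)c2c1Oc1cccc(c1)CCc1ccc(OC(C)C)c(c1)Oc1ccc(cc1)CS(=O)(=O)C2
A3 | alternative 2 | open-chain four-ring benzylic pinacol boronate with the B–C two-carbon bridge (configuration at the boron-bearing carbon immaterial) | COc1ccc(OCc2ccccc2)c(CO[Si](C(C)C)(C(C)C)C(C)C)c1Oc1cccc(CC(B2OC(C)(C)C(C)(C)O2)c2ccc(OCc3ccccc3)c(Oc3ccc(CO[Si](C(C)C)(C(C)C)C(C)C)cc3)c2)c1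
A4 | alternative 3 | macrocyclic 3-aryloxy quinone monoketal | O=C1C=CC(OC)(OC)C2=C1CCc1ccc(cc1)Oc1cc(ccc1OCc1ccccc1)CCc1cccc(c1)O2
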